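- The violet run held 99 mM of product at 130 h, from 200 mM of substrate and 160 mM of partner. It had climbed from 85 mM over the previous 2.25 d, although the overall equation still left it 0.0610 M of partner.

| flask | substrate | partner | time |
|---|---|---|---|
| violet | 200 mM | 160 mM |  |
| blue | 80.0 mM | 40.0 mM |  |
| green | 400 mM | 160 mM |  |
| grey | 600 mM | 480 mM | 130 h |

| violet run: time / h | violet run: [product] / mM | blue run: time / h | blue run: [product] / mM | green run: time / h | green run: [product] / mM |
|---|---|---|---|---|---|
| 5.2 | 19 | 5.2 | 0 | 5.2 | 36 |
| 8.9 | 34 | 8.9 | 4 | 8.9 | 55 |
| 15 | 45 | 15 | 6 | 15 | 79 |
| 26 | 63 | 26 | 8 | 26 | 98 |
| 44 | 79 | 44 | 10 | 44 | 116 |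
| 76 | 85 | 76 | 9 | 76 | 123 |
| 130 | 99 | 130 | 13 | 130 | 134 |

(scatter of a reading: 3 mM)

* how the opening rate goes with [substrate] round the charge of the violet run: the exponent of the rate at two percent of substrate gone to product (one fixed amount of product, the same in the runs compared)
* how the opening rate goes with [partner] round the charge of the violet run: the exponent of the rate at two percent of substrate gone to product
* product in the grey run at 130 h, as a share of the substrate charged

- Overall: substrate + partner -> product.
- Constant volume, constant temperature.
- The analysis sees a species whether free or bound.
- An order is taken over about fifteen percent of the charge, up and down.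

- I carried one quantity, the odds of a flask: product at 130 h divided by the substrate charged and not found as product 0.980. It is a snapshot at that one time, not a mean over the curve, and the substrate not found as product includes substrate still unreacted, so it mixes conversion with the split between product and loss; the figure given is for the violet run.
- I began with the main step alone. In the grey run the partner is the limiting reagent, so that step allowed a share of 80.0%. The violet run has the same charge ratio and stood at 49.5%, gaining 0.0140 M over its last interval, so I tried a second process.
- I added a loss of substrate. The green run doubled the violet substrate at equal partner, and its odds were 0.504, so the violet odds were twice the green. I therefore took the odds to go as one over [substrate]. With an exponent of one in [partner], the grey run, with both charges multiplied by 3.00, kept the violet odds and dropped to 49.5%.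
- Last I let the partner exponent float. The blue run gave odds of 0.194, which against the violet run meant an exponent of 1.83, resting on a reading of 13 mM with a scatter of 3 mM.
- That put the grey odds at 2.44 and the share at 70.9%. I committed to that share, to 1.83 for the partner order, and to 0.922 for the substrate order, read from the first green and violet readings.
- The forecast differed from my reckoning: it gave orders of 1 and 1 and a share of 69%, on an equilibrium “with the reverse rate rising sublinearly”.
- The flask gave 1.0 for substrate, 1.4 for partner, and a grey share of 59.8%.

    2 partner ⇌ reagent dimer, settled at all times (9.190 L mol⁻¹)
    substrate + reagent dimer → product + partner (0.4932 L mol⁻¹ h⁻¹)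
    substrate + partner + product → 2 product (4.572 L² mol⁻² h⁻¹)
    2 substrate → homo dimer (0.1534 L mol⁻¹ h⁻¹)

- The grey odds were 1.49, lower than my 2.44. Putting 1.4 in place of my blue-based exponent gave odds of 1.44, a share of 59.0%. The odds stayed this low because substrate left as homo dimer. In the simulated grey run without that conversion, the share rose from 59.8% to 80.0%, odds of 4.00, which is the 80.0% the partner charge allows.

The runs come from a simulation with constants of no real substance.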